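The route rests on opening the pyran ring of the lower flavan-3-ol unit (O1, C2, C3, C4, C4a, C8a) into a four-atom and a two-atom piece. The key step exploits that the C4a–C8a edge of resorcinol ring A, with phenolic O1 and the doubly benzylic C4, is a latent ortho-quinone methide, and that C2–C3 is an (E)-styryl enol carbonate. One acid-catalysed inverse-demand oxa-Diels–Alder reaction joins them, makes O1–C2 and C3–C4, closes the last ring and sets C2, C3 and C4 all-trans. Its precursor is an ortho-hydroxybenzhydrol whose carbinol carbon already carries the finished (2R,3R)-dihydroflavonol unit; global hydrogenolysis ends the route.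

Key step: step 13

Assumption: atom numbers O1 to C8a refer to the lower flavan-3-ol unit. The acid of step 13 is taken to shield one face of the quinone methide; a trial shows which enantiomer of the acid leads to 4S (the two outcomes are diastereomers, because the upper unit is enantiopure).

Step 1
Reactants: 1 3,4,5-tris(benzyloxy)benzaldehyde
Product: 2 3,4,5-tris(benzyloxy)-2-iodobenzaldehyde
Conditions: I2, CF3CO2Ag, CH2Cl2, 0 °C to rt, dark
Reagents that add atoms: iodine, II
Why: Silver-assisted electrophilic aromatic iodination; the two free ring positions of 1 are equivalent and lie ortho and para to benzyloxy groups, so a single mono-iodide is expected, and the iodine later serves as the handle for the C4–aryl bond.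

Step 2
Reactants: 3 1-[4-(benzyloxy)-2-hydroxyphenyl]ethan-1-one
Product: 4 1-[4-(benzyloxy)-2-(methoxymethoxy)phenyl]ethan-1-one
Conditions: MOMCl, i-Pr2NEt, CH2Cl2, 0 to 40 °C
Reagents that add atoms: chloromethyl methyl ether, COCCl
Why: Williamson-type O-alkylation (MOM protection) masks the chelated phenol so that the later nucleophilic epoxidation meets no free 2'-phenoxide.

Step 3
Reactants: 2 3,4,5-tris(benzyloxy)-2-iodobenzaldehyde; 4 1-[4-(benzyloxy)-2-(methoxymethoxy)phenyl]ethan-1-one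
Product: 5 (E)-1-[4-(benzyloxy)-2-(methoxymethoxy)phenyl]-3-[3,4,5-tris(benzyloxy)-2-iodophenyl]prop-2-en-1-one
Conditions: KOH, EtOH/THF, rt
Reagents that add atoms: none
Why: Claisen–Schmidt aldol condensation; only 4 can enolise and dehydration gives the conjugated E-enone.

Step 4
Reactants: 5 (E)-chalcone
Product: 6 [4-(benzyloxy)-2-(methoxymethoxy)phenyl][(2R,3S)-3-(3,4,5-tris(benzyloxy)-2-iodophenyl)oxiran-2-yl]methanone
Conditions: poly-L-leucine, urea·H2O2, DBU, THF, rt
Reagents that add atoms: urea–hydrogen peroxide, OO.NC(N)=O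
Why: Juliá–Colonna epoxidation (asymmetric Weitz–Scheffer reaction): the helical poly-L-leucine delivers hydroperoxide to one face of the E-enone, which should give the trans (2R,3S)-epoxide.

Step 5
Reactants: 6 (2R,3S)-epoxy ketone
Product: 8 (2R,3R)-7-(benzyloxy)-3-hydroxy-2-[3,4,5-tris(benzyloxy)-2-iodophenyl]-2,3-dihydro-4H-chromen-4-one, via phenol epoxide 7 (not isolated)
Conditions: conc. HCl, MeOH/THF, 50 °C
Reagents that add atoms: none
Why: Acidic MOM cleavage followed by 6-endo-tet opening of the epoxide by the freed phenol at the benzylic carbon (activated by the para benzyloxy group) with inversion, while the α-carbon keeps its oxygen, is the established chalcone-epoxide route to trans-dihydroflavonols and should set (2R,3R).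

Step 6
Reactants: 8 (2R,3R)-iodo-dihydroflavonol
Product: 9 (2R,3R)-3,7-bis(benzyloxy)-2-[3,4,5-tris(benzyloxy)-2-iodophenyl]-2,3-dihydro-4H-chromen-4-one
Conditions: BnBr, Ag2O, CH2Cl2, rt, dark
Reagents that add atoms: benzyl bromide, BrCc1ccccc1
Why: Silver oxide-mediated O-benzylation under non-basic conditions avoids enolisation of the α-hydroxy ketone (C2 and C3 are kept) and blocks the 3-OH, which would otherwise add to the quinone methide of step 13.

Step 7
Reactants: 10 4-(benzyloxy)-2-hydroxybenzaldehyde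
Product: 11 4-(benzyloxy)-2-[(tert-butyldimethylsilyl)oxy]benzaldehyde
Conditions: TBSCl, imidazole, DMF, rt
Reagents that add atoms: tert-butyldimethylsilyl chloride, CC(C)(C)[Si](C)(C)Cl
Why: Imidazole-promoted silyl ether formation removes the acidic phenol proton that would quench the organochromium reagent of step 8.

Step 8
Reactants: 9 (2R,3R)-3-O-benzyl iodo-dihydroflavonol; 11 silylated aldehyde
Product: 13 (2R,3R)-3,7-bis(benzyloxy)-2-{3,4,5-tris(benzyloxy)-2-[(RS)-[4-(benzyloxy)-2-hydroxyphenyl](hydroxy)methyl]phenyl}-2,3-dihydro-4H-chromen-4-one, via silyl ether 12 (not isolated)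
Conditions: NiCl2 (5 mol%), CrCl2 (4 equiv), DMF, rt; aqueous work-up; then TBAF/AcOH (1:1), THF, 0 °C on the crude
Reagents that add atoms: none
Why: Nozaki–Hiyama–Kishi coupling: zerovalent nickel inserts into the C–I bond, the aryl group passes to trivalent chromium and adds to the aldehyde only (ketone, ethers and silyl ether are tolerated), and fluoride then frees the phenol; the new carbinol centre is left as a mixture because it becomes sp2 in step 13.

Step 9
Reactants: 1 3,4,5-tris(benzyloxy)benzaldehyde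
Product: 14 2-[(E)-2-(3,4,5-tris(benzyloxy)phenyl)ethenyl]-4,4,5,5-tetramethyl-1,3,2-dioxaborolane
Conditions: CH2(Bpin)2, lithium 2,2,6,6-tetramethylpiperidide (LiTMP), THF, 0 °C; then 1, −78 °C to rt
Reagents that add atoms: bis[(pinacolato)boryl]methane, CC1(C)OB(CB2OC(C)(C)C(C)(C)O2)OC1(C)C
Why: Boron–Wittig olefination: the lithiated geminal bis(boronate) adds to the aldehyde and syn B–O elimination from the favoured anti adduct gives the E-alkenylboronate.

Step 10
Reactants: 14 (E)-alkenylboronate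
Product: 15 potassium (E)-trifluoro[2-(3,4,5-tris(benzyloxy)phenyl)ethenyl]borate
Conditions: KHF2, MeOH/H2O, rt
Reagents that add atoms: potassium hydrogen difluoride, F[H-]F.[K+]
Why: Fluoride exchange at boron turns the pinacol ester into the bench-stable trifluoroborate with the alkene geometry untouched.

Step 11
Reactants: 15 potassium (E)-alkenyltrifluoroborate
Product: 16 (E)-2-[3,4,5-tris(benzyloxy)phenyl]ethenyl acetate
Conditions: AcOH, Cu(OAc)2 (10 mol%), DMAP, 4 Å MS, O2 (1 atm), MeCN, 60 °C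
Reagents that add atoms: acetic acid, CC(=O)O
Why: Chan–Lam-type oxidative C–O coupling of an alkenyltrifluoroborate with a carboxylic acid under copper catalysis proceeds with retention at the alkenyl carbon, so the enol acetate should be E.

Step 12
Reactants: 16 (E)-enol acetate
Product: 18 benzyl (E)-2-[3,4,5-tris(benzyloxy)phenyl]ethenyl carbonate, via lithium enolate 17 (not isolated)
Conditions: MeLi (2 equiv), DME, 0 °C; then CbzCl (2.2 equiv), −78 °C to 0 °C
Reagents that add atoms: benzyl chloroformate, O=C(Cl)OCc1ccccc1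
Why: Methyllithium cleaves the enol acetate to the lithium enolate with retention of geometry and the hard chloroformate acylates it on oxygen (enolate O-acylation), which gives the E-enol carbonate whose benzyl group falls in the last step.

Step 13
Reactants: 13 ortho-hydroxybenzhydrol; 18 (E)-enol benzyl carbonate (1.5 equiv)
Product: 20 benzyl (2R,3S,4S)-7-(benzyloxy)-4-{2,3,4-tris(benzyloxy)-6-[(2R,3R)-3,7-bis(benzyloxy)-4-oxo-3,4-dihydro-2H-chromen-2-yl]phenyl}-2-[3,4,5-tris(benzyloxy)phenyl]-3,4-dihydro-2H-chromen-3-yl carbonate, via ortho-quinone methide 19 (not isolated)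
Conditions: 3,3'-bis(2,4,6-triisopropylphenyl)-BINOL N-triflylphosphoramide (10 mol%, enantiomer chosen for the 4S configuration of 20), 5 Å MS, toluene, −20 °C to rt
Reagents that add atoms: none
Why: Proposed new method: the acid dehydrates 13 to the E-configured ortho-quinone methide 19 (ring A oxygen as carbonyl, C4 as exocyclic methide carbon, stabilised by the para benzyloxy group), which stays paired with the chiral phosphoramide anion and takes up 18 as the 2π partner of an inverse-electron-demand oxa-[4+2] cycloaddition; the closest known reaction type is the Brønsted acid-catalysed cycloaddition of in situ ortho-quinone methides with styrenes and β-alkylstyrenes to 2,4-cis-chromans, not yet shown for a β-acyloxystyrene. The pyran ring closes by this [4+2] mode, with C3–C4 bond formation running ahead of O1–C2 (in the stepwise limit a 6-endo-trig capture of the C2 benzylic cation by the ring A oxygen). Regiochemistry should follow the styrene sense, because positive charge is best placed on the carbon para to the 4-benzyloxy group of the trioxygenated ring whereas the carbonate oxygen is a poor π donor, so the carbon bearing the carbonate attacks C4. C2 and C3 are set trans by the E geometry of 18 (suprafacial addition), C4 is set cis to the C2 aryl group by the endo approach of that aryl under the quinone methide (together the all-trans array), and the absolute sense (4S, hence 3S and 2R) is controlled by the chiral acid, the (2R,3R) upper unit making any minor facial isomer a separable diastereomer. The step needs 18 to outrun Friedel–Crafts attack of the benzyloxy-arenes and self-trapping; the 3-O-benzyl group of the upper unit removes the only internal hydroxyl (it would close a six-membered ether), and an excess of 18 with molecular sieves at low temperature favours cycloaddition.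

Step 14
Reactants: 20 protected cycloadduct
Product: 21 (2R,3R)-2-{2-[(2R,3S,4S)-3,7-dihydroxy-2-(3,4,5-trihydroxyphenyl)-3,4-dihydro-2H-chromen-4-yl]-3,4,5-trihydroxyphenyl}-3,7-dihydroxy-2,3-dihydro-4H-chromen-4-one (CNP0310728.2)
Conditions: H2 (1 atm), Pd(OH)2/C, THF/MeOH, rt
Reagents that add atoms: none
Why: Palladium-catalysed hydrogenolysis cleaves the nine benzyl ethers and the benzyl carbonate (which then loses CO2) under neutral conditions that should leave the ketone, the two pyran C–O bonds and all five stereocentres untouched.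

Compound list

1 | 3,4,5-tris(benzyloxy)benzaldehyde | O=Cc1cc(OCc2ccccc2)c(OCc2ccccc2)c(OCc2ccccc2)c1 | starting material
2 | 3,4,5-tris(benzyloxy)-2-iodobenzaldehyde | O=Cc1cc(OCc2ccccc2)c(OCc2ccccc2)c(OCc2ccccc2)c1I | intermediate
3 | 1-[4-(benzyloxy)-2-hydroxyphenyl]ethan-1-one | CC(=O)c1ccc(OCc2ccccc2)cc1O | starting material
4 | 1-[4-(benzyloxy)-2-(methoxymethoxy)phenyl]ethan-1-one | CC(=O)c1ccc(OCc2ccccc2)cc1OCOC | intermediate
5 | (E)-1-[4-(benzyloxy)-2-(methoxymethoxy)phenyl]-3-[3,4,5-tris(benzyloxy)-2-iodophenyl]prop-2-en-1-one | COCOc1cc(OCc2ccccc2)ccc1C(=O)/C=C/c1cc(OCc2ccccc2)c(OCc2ccccc2)c(OCc2ccccc2)c1I | intermediate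
6 | [4-(benzyloxy)-2-(methoxymethoxy)phenyl][(2R,3S)-3-(3,4,5-tris(benzyloxy)-2-iodophenyl)oxiran-2-yl]methanone | COCOc1cc(OCc2ccccc2)ccc1C(=O)[C@@H]1O[C@H]1c1cc(OCc2ccccc2)c(OCc2ccccc2)c(OCc2ccccc2)c1I | intermediate
7 | [4-(benzyloxy)-2-hydroxyphenyl][(2R,3S)-3-(3,4,5-tris(benzyloxy)-2-iodophenyl)oxiran-2-yl]methanone | Oc1cc(OCc2ccccc2)ccc1C(=O)[C@@H]1O[C@H]1c1cc(OCc2ccccc2)c(OCc2ccccc2)c(OCc2ccccc2)c1I | intermediate (not isolated)
8 | (2R,3R)-7-(benzyloxy)-3-hydroxy-2-[3,4,5-tris(benzyloxy)-2-iodophenyl]-2,3-dihydro-4H-chromen-4-one | O=C1c2ccc(OCc3ccccc3)cc2O[C@H](c2cc(OCc3ccccc3)c(OCc3ccccc3)c(OCc3ccccc3)c2I)[C@H]1O | intermediate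
9 | (2R,3R)-3,7-bis(benzyloxy)-2-[3,4,5-tris(benzyloxy)-2-iodophenyl]-2,3-dihydro-4H-chromen-4-one | O=C1c2ccc(OCc3ccccc3)cc2O[C@H](c2cc(OCc3ccccc3)c(OCc3ccccc3)c(OCc3ccccc3)c2I)[C@H]1OCc1ccccc1 | intermediate
10 | 4-(benzyloxy)-2-hydroxybenzaldehyde | O=Cc1ccc(OCc2ccccc2)cc1O | starting material
11 | 4-(benzyloxy)-2-[(tert-butyldimethylsilyl)oxy]benzaldehyde | O=Cc1ccc(OCc2ccccc2)cc1O[Si](C)(C)C(C)(C)C | intermediate
12 | (2R,3R)-3,7-bis(benzyloxy)-2-{3,4,5-tris(benzyloxy)-2-[(RS)-[4-(benzyloxy)-2-(tert-butyldimethylsilyloxy)phenyl](hydroxy)methyl]phenyl}-2,3-dihydro-4H-chromen-4-one | O=C1c2ccc(OCc3ccccc3)cc2O[C@H](c2cc(OCc3ccccc3)c(OCc3ccccc3)c(OCc3ccccc3)c2C(O)c2ccc(OCc3ccccc3)cc2O[Si](C)(C)C(C)(C)C)[C@H]1OCc1ccccc1 | intermediate (not isolated)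
13 | (2R,3R)-3,7-bis(benzyloxy)-2-{3,4,5-tris(benzyloxy)-2-[(RS)-[4-(benzyloxy)-2-hydroxyphenyl](hydroxy)methyl]phenyl}-2,3-dihydro-4H-chromen-4-one | O=C1c2ccc(OCc3ccccc3)cc2O[C@H](c2cc(OCc3ccccc3)c(OCc3ccccc3)c(OCc3ccccc3)c2C(O)c2ccc(OCc3ccccc3)cc2O)[C@H]1OCc1ccccc1 | intermediate
14 | 2-[(E)-2-(3,4,5-tris(benzyloxy)phenyl)ethenyl]-4,4,5,5-tetramethyl-1,3,2-dioxaborolane | CC1(C)OB(/C=C/c2cc(OCc3ccccc3)c(OCc3ccccc3)c(OCc3ccccc3)c2)OC1(C)C | intermediate
15 | potassium (E)-trifluoro[2-(3,4,5-tris(benzyloxy)phenyl)ethenyl]borate | [K+].F[B-](F)(F)/C=C/c1cc(OCc2ccccc2)c(OCc2ccccc2)c(OCc2ccccc2)c1 | intermediate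
16 | (E)-2-[3,4,5-tris(benzyloxy)phenyl]ethenyl acetate | CC(=O)O/C=C/c1cc(OCc2ccccc2)c(OCc2ccccc2)c(OCc2ccccc2)c1 | intermediate
17 | lithium (E)-2-[3,4,5-tris(benzyloxy)phenyl]ethen-1-olate | [Li+].[O-]/C=C/c1cc(OCc2ccccc2)c(OCc2ccccc2)c(OCc2ccccc2)c1 | intermediate (not isolated)
18 | benzyl (E)-2-[3,4,5-tris(benzyloxy)phenyl]ethenyl carbonate | O=C(OCc1ccccc1)O/C=C/c1cc(OCc2ccccc2)c(OCc2ccccc2)c(OCc2ccccc2)c1 | intermediate
19 | (2R,3R)-3,7-bis(benzyloxy)-2-{3,4,5-tris(benzyloxy)-2-[(E)-(4-(benzyloxy)-6-oxocyclohexa-2,4-dien-1-ylidene)methyl]phenyl}-2,3-dihydro-4H-chromen-4-one | O=C1c2ccc(OCc3ccccc3)cc2O[C@H](c2cc(OCc3ccccc3)c(OCc3ccccc3)c(OCc3ccccc3)c2/C=C2/C(=O)C=C(OCc3ccccc3)C=C2)[C@H]1OCc1ccccc1 | intermediate (not isolated)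
20 | benzyl (2R,3S,4S)-7-(benzyloxy)-4-{2,3,4-tris(benzyloxy)-6-[(2R,3R)-3,7-bis(benzyloxy)-4-oxo-3,4-dihydro-2H-chromen-2-yl]phenyl}-2-[3,4,5-tris(benzyloxy)phenyl]-3,4-dihydro-2H-chromen-3-yl carbonate | O=C1c2ccc(OCc3ccccc3)cc2O[C@H](c2cc(OCc3ccccc3)c(OCc3ccccc3)c(OCc3ccccc3)c2[C@@H]2c3ccc(OCc4ccccc4)cc3O[C@H](c3cc(OCc4ccccc4)c(OCc4ccccc4)c(OCc4ccccc4)c3)[C@H]2OC(=O)OCc2ccccc2)[C@H]1OCc1ccccc1 | intermediate
21 | (2R,3R)-2-{2-[(2R,3S,4S)-3,7-dihydroxy-2-(3,4,5-trihydroxyphenyl)-3,4-dihydro-2H-chromen-4-yl]-3,4,5-trihydroxyphenyl}-3,7-dihydroxy-2,3-dihydro-4H-chromen-4-one | O=C1c2ccc(O)cc2O[C@H](c2cc(O)c(O)c(O)c2[C@@H]2c3ccc(O)cc3O[C@H](c3cc(O)c(O)c(O)c3)[C@H]2O)[C@H]1O | target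

Total step count: 14. Longest linear sequence: 8 steps (steps 1, 3, 4, 5, 6, 8, 13, 14).

Steps most likely to fail

Step 13 (key step). What may go wrong: addition in the enol sense (wrong regiochemistry), cycloaddition too slow to compete with Friedel–Crafts consumption of the quinone methide by the benzyloxy-arenes, or weak facial control. The fallback closes the same ring, still last, in a stepwise way with known chemistry; it sets out from 13 (with boronate 14) and comes back to the route at 21. Conjugate addition of 14 to the quinone methide generated from 13, catalysed by a chiral 3,3'-dibromo-BINOL (the antipode that gives the 4S centre; 4 Å MS, toluene), should give the (E)-triarylpropenyl phenol F1 with C4 set. Silylation (TBSCl, imidazole, DMF) gives its tert-butyldimethylsilyl ether F2. Shi epoxidation (ketone catalyst from L-sorbose, KHSO5 as Oxone, buffered MeCN/dimethoxymethane/water, 0 °C) gives the trans-(S,S)-epoxide F3 under reagent control. TBAF/AcOH followed by catalytic camphorsulfonic acid in CH2Cl2 frees the phenol, which opens the epoxide 6-endo at the benzylic carbon with inversion to the nonabenzyl 2,3-trans-flavan-3-ol F4. Hydrogenolysis of F4 under the conditions of step 14 gives 21.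

Step 8. What may go wrong: slow oxidative addition and transmetalation at the doubly ortho-substituted iodide, reduction of the C–I bond instead of coupling, and sluggish addition to the hindered, electron-rich aldehyde. The fallback sets out from 9 and comes back at 12. Miyaura borylation of 9 (B2pin2, PdCl2(dppf), KOAc, dioxane, 80 °C) gives the pinacol arylboronate F5; rhodium-catalysed 1,2-addition of F5 to aldehyde 11 ([RhCl(cod)]2, t-Bu3P, K2CO3, dioxane/H2O, 60 °C), which is selective for aldehydes over ketones, gives silyl ether 12, which is desilylated as in step 8.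

Step 5. What may go wrong: under protic acid the epoxide may open the 5-exo way toward aurone-type products, suffer aryl migration, or be captured by methanol before the phenol closes the ring. The fallback sets out from 6 and comes back at 8. Benzyl mercaptan with SnCl4 (CH2Cl2, −20 °C) opens the epoxide at the benzylic carbon and removes the MOM group to give the β-benzylsulfanyl α-hydroxy ketone F6 (C3 epimers, α-centre retained); thiophilic activation with AgBF4 (CH2Cl2, 0 °C) then lets the phenol displace sulfur at the benzylic carbon, the trans arrangement being favoured, to give 8.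

Further compounds

F1 | step 13 | (2R,3R)-3,7-bis(benzyloxy)-2-{3,4,5-tris(benzyloxy)-2-[(1S,2E)-1-(4-(benzyloxy)-2-hydroxyphenyl)-3-(3,4,5-tris(benzyloxy)phenyl)prop-2-en-1-yl]phenyl}-2,3-dihydro-4H-chromen-4-one | O=C1c2ccc(OCc3ccccc3)cc2O[C@H](c2cc(OCc3ccccc3)c(OCc3ccccc3)c(OCc3ccccc3)c2[C@@H](/C=C/c2cc(OCc3ccccc3)c(OCc3ccccc3)c(OCc3ccccc3)c2)c2ccc(OCc3ccccc3)cc2O)[C@H]1OCc1ccccc1
F2 | step 13 | tert-butyldimethylsilyl ether of F1 at the ring A phenol | O=C1c2ccc(OCc3ccccc3)cc2O[C@H](c2cc(OCc3ccccc3)c(OCc3ccccc3)c(OCc3ccccc3)c2[C@@H](/C=C/c2cc(OCc3ccccc3)c(OCc3ccccc3)c(OCc3ccccc3)c2)c2ccc(OCc3ccccc3)cc2O[Si](C)(C)C(C)(C)C)[C@H]1OCc1ccccc1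
F3 | step 13 | trans-(S,S)-epoxide of F2: (2R,3R)-3,7-bis(benzyloxy)-2-{3,4,5-tris(benzyloxy)-2-[(S)-[4-(benzyloxy)-2-(tert-butyldimethylsilyloxy)phenyl][(2S,3S)-3-(3,4,5-tris(benzyloxy)phenyl)oxiran-2-yl]methyl]phenyl}-2,3-dihydro-4H-chromen-4-one | O=C1c2ccc(OCc3ccccc3)cc2O[C@H](c2cc(OCc3ccccc3)c(OCc3ccccc3)c(OCc3ccccc3)c2[C@@H]([C@@H]2O[C@H]2c2cc(OCc3ccccc3)c(OCc3ccccc3)c(OCc3ccccc3)c2)c2ccc(OCc3ccccc3)cc2O[Si](C)(C)C(C)(C)C)[C@H]1OCc1ccccc1
F4 | step 13 | (2R,3R)-3,7-bis(benzyloxy)-2-{3,4,5-tris(benzyloxy)-2-[(2R,3S,4S)-7-(benzyloxy)-3-hydroxy-2-(3,4,5-tris(benzyloxy)phenyl)-3,4-dihydro-2H-chromen-4-yl]phenyl}-2,3-dihydro-4H-chromen-4-one | O=C1c2ccc(OCc3ccccc3)cc2O[C@H](c2cc(OCc3ccccc3)c(OCc3ccccc3)c(OCc3ccccc3)c2[C@@H]2c3ccc(OCc4ccccc4)cc3O[C@H](c3cc(OCc4ccccc4)c(OCc4ccccc4)c(OCc4ccccc4)c3)[C@H]2O)[C@H]1OCc1ccccc1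
F5 | step 8 | (2R,3R)-3,7-bis(benzyloxy)-2-[3,4,5-tris(benzyloxy)-2-(4,4,5,5-tetramethyl-1,3,2-dioxaborolan-2-yl)phenyl]-2,3-dihydro-4H-chromen-4-one | O=C1c2ccc(OCc3ccccc3)cc2O[C@H](c2cc(OCc3ccccc3)c(OCc3ccccc3)c(OCc3ccccc3)c2B2OC(C)(C)C(C)(C)O2)[C@H]1OCc1ccccc1
F6 | step 5 | (2S,3RS)-3-(benzylsulfanyl)-1-[4-(benzyloxy)-2-hydroxyphenyl]-2-hydroxy-3-[3,4,5-tris(benzyloxy)-2-iodophenyl]propan-1-one | Oc1cc(OCc2ccccc2)ccc1C(=O)[C@H](O)C(SCc1ccccc1)c1cc(OCc2ccccc2)c(OCc2ccccc2)c(OCc2ccccc2)c1I
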